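The flavan is cut at C3–C4 of ring C. The feature used is that C4 sits on C4a of ring A as a benzylic carbon while C2 is a CH next to O1: a formyl group on ring A can hand its carbon to C3 and its hydrogen to C2 of a 1-arylvinyl ether carried by O1. One enantioselective rhodium-catalysed intramolecular hydroacylation of aldehyde 16, a 3-prenyl-2-(1-arylvinyloxy)benzaldehyde with MOM-masked phenols, should thus close ring C, form C3–C4 and set C2 as (S)-chroman-4-one 17. The C4 carbonyl is afterwards removed with the help of the peri 5-OH, and the MOM ethers are cleaved.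

Key step: step 10

Remark: the sense of induction of the new rhodium step cannot be fixed in advance, so DTBM-SEGPHOS stands for whichever ligand antipode delivers (S)-17; C2 keeps the descriptor (S) from 17 to 22 because its priorities (O1 > aryl > C3 > H) never change.

Step 1
Reactants: 1 2,4,6-trihydroxybenzaldehyde
Product: 2 2-hydroxy-4,6-bis(methoxymethoxy)benzaldehyde
Conditions: MOMCl (2.1 equiv), i-Pr2NEt, CH2Cl2, 0 °C to rt
Reagents that add atoms: chloromethyl methyl ether, COCCl
Why: Base-mediated O-alkylation (MOM ether formation), in which the hydroxyl hydrogen-bonded to the formyl oxygen is the least nucleophilic, so two equivalents should stop at the 4,6-bis-ether and leave the 2-OH free.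

Step 2
Reactants: 2 2-hydroxy-4,6-bis(methoxymethoxy)benzaldehyde; 3 3-chloro-3-methylbut-1-yne
Product: 4 2-[(2-methylbut-3-yn-2-yl)oxy]-4,6-bis(methoxymethoxy)benzaldehyde
Conditions: CuCl2·2H2O (1 mol%), DBU, MeCN, 0 °C
Reagents that add atoms: none
Why: Copper-catalysed propargylic substitution (O-propargylation of a phenol by a tertiary propargyl chloride), in which DBU fully deprotonates the chelated phenol and the copper-activated electrophile is captured at the tertiary carbon without touching the aldehyde.

Step 3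
Reactants: 4 2-[(2-methylbut-3-yn-2-yl)oxy]-4,6-bis(methoxymethoxy)benzaldehyde
Product: 5 2-[(2-methylbut-3-en-2-yl)oxy]-4,6-bis(methoxymethoxy)benzaldehyde
Conditions: H2 (1 atm), Pd/CaCO3 poisoned with Pb(OAc)2 (Lindlar catalyst), quinoline, EtOAc, rt
Reagents that add atoms: none
Why: Lindlar semihydrogenation, in which the poisoned palladium surface reduces the terminal alkyne to the vinyl group and stops there, leaving the aryl aldehyde and the acetals intact.

Step 4
Reactants: 5 2-[(2-methylbut-3-en-2-yl)oxy]-4,6-bis(methoxymethoxy)benzaldehyde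
Product: 7 2-hydroxy-4,6-bis(methoxymethoxy)-3-(3-methylbut-2-en-1-yl)benzaldehyde, via ortho-dienone 6 (not isolated)
Conditions: N,N-diethylaniline, 130 °C
Reagents that add atoms: none
Why: Aromatic Claisen rearrangement ([3,3]-sigmatropic shift, then enolisation of dienone 6), in which the only ortho carbon bearing hydrogen is C3 and the allyl unit inverts, so the 1,1-dimethylallyl ether becomes a C-prenyl group beside the regenerated phenol.

Step 5
Reactants: 8 3-bromo-5-methoxyphenol
Product: 9 1-bromo-3-methoxy-5-(methoxymethoxy)benzene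
Conditions: MOMCl, i-Pr2NEt, CH2Cl2, 0 °C to rt
Reagents that add atoms: chloromethyl methyl ether, COCCl
Why: MOM ether formation (O-alkylation) at the single phenol, with the aryl bromide and the methyl ether as spectators.

Step 6
Reactants: 9 1-bromo-3-methoxy-5-(methoxymethoxy)benzene; 10 N-methoxy-N-methylacetamide
Product: 12 1-[3-methoxy-5-(methoxymethoxy)phenyl]ethan-1-one, via aryllithium 11 (not isolated)
Conditions: n-BuLi, THF, −78 °C; then 10, −78 to 0 °C; H2O
Reagents that add atoms: none
Why: Bromine–lithium exchange followed by acylation with a Weinreb amide, where exchange at −78 °C outruns ortho-lithiation and the chelated tetrahedral adduct holds until work-up, so the methyl ketone should form without over-addition.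

Step 7
Reactants: 12 1-[3-methoxy-5-(methoxymethoxy)phenyl]ethan-1-one
Product: 14 1-[3-methoxy-5-(methoxymethoxy)phenyl]ethenyl trifluoromethanesulfonate, via potassium enolate 13 (not isolated)
Conditions: KN(SiMe3)2, THF, −78 °C; then PhNTf2, −78 to 0 °C
Reagents that add atoms: N-phenylbis(trifluoromethanesulfonimide), O=S(=O)(N(c1ccccc1)S(=O)(=O)C(F)(F)F)C(F)(F)F
Why: Enolate O-sulfonylation (enol triflate synthesis), in which the methyl ketone has a single enolisable site and the base-only conditions keep the MOM ether.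

Step 8
Reactants: 14 1-[3-methoxy-5-(methoxymethoxy)phenyl]ethenyl trifluoromethanesulfonate
Product: 15 2-{1-[3-methoxy-5-(methoxymethoxy)phenyl]ethenyl}-4,4,5,5-tetramethyl-1,3,2-dioxaborolane
Conditions: B2pin2, PdCl2(PPh3)2 (3 mol%), PPh3, KOPh, toluene, 50 °C
Reagents that add atoms: bis(pinacolato)diboron, CC1(C)OB(OC1(C)C)B1OC(C)(C)C(C)(C)O1
Why: Miyaura borylation of an alkenyl triflate, in which oxidative addition of zerovalent palladium, transmetalation with the phenoxide-activated diboron and reductive elimination give the 1-arylvinyl boronate with the double bond in place.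

Step 9
Reactants: 7 2-hydroxy-4,6-bis(methoxymethoxy)-3-(3-methylbut-2-en-1-yl)benzaldehyde; 15 2-{1-[3-methoxy-5-(methoxymethoxy)phenyl]ethenyl}-4,4,5,5-tetramethyl-1,3,2-dioxaborolane
Product: 16 4,6-bis(methoxymethoxy)-2-({1-[3-methoxy-5-(methoxymethoxy)phenyl]ethenyl}oxy)-3-(3-methylbut-2-en-1-yl)benzaldehyde
Conditions: 15 (2 equiv), Cu(OAc)2 (2 equiv), pyridine, 4 Å MS, CH2Cl2, dry air, rt
Reagents that add atoms: none
Why: Chan–Lam oxidative C–O coupling (O-alkenylation of a phenol with an alkenyl boronate), in which transmetalation to divalent copper, phenoxide coordination and reductive elimination from a higher-valent copper centre form the aryl 1-arylvinyl ether at room temperature under near-neutral conditions that spare the aldehyde, the prenyl group and the acetals.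

Step 10
Reactants: 16 4,6-bis(methoxymethoxy)-2-({1-[3-methoxy-5-(methoxymethoxy)phenyl]ethenyl}oxy)-3-(3-methylbut-2-en-1-yl)benzaldehyde
Product: 17 (2S)-5,7-bis(methoxymethoxy)-2-[3-methoxy-5-(methoxymethoxy)phenyl]-8-(3-methylbut-2-en-1-yl)chroman-4-one
Conditions: [Rh(cod)Cl]2 (5 mol%), the appropriate DTBM-SEGPHOS enantiomer (11 mol%), NaB[3,5-(CF3)2C6H3]4 (10 mol%), 1,4-dioxane, 4 Å MS, 60 °C, Ar
Reagents that add atoms: none
Why: Proposed new method: the cationic monovalent rhodium–bisphosphine complex inserts into the formyl C–H bond of 16 (the flanking aryl ether oxygens can hold the acyl rhodium hydride and slow decarbonylation), the pendant enol ether coordinates, hydride passes to its internal aryl- and oxygen-bearing carbon (C2) while rhodium takes the terminal CH2 (C3), and C–C reductive elimination joins C3 to the acyl carbon C4. The closest known reaction type is the rhodium–bisphosphine enantioselective intramolecular hydroacylation of 1,1-disubstituted alkenes held ortho to an aryl aldehyde, which turns 2-(1-substituted vinyl)benzaldehydes into 3-substituted indanones (and ortho-allylbenzaldehydes into tetralones by endo closure); new here are the oxygen atom in the tether and the enol ether as acceptor. Ring C closes in a formal 6-endo-trig mode through a seven-membered acyl–alkyl rhodacycle. The C2 stereocentre is set in the hydride transfer, where the axially chiral bisphosphine differentiates the two faces of the prochiral alkene; the enantiomer of DTBM-SEGPHOS that furnishes the (S) product is the one used. The step needs endo over exo regioselectivity, which the oxygen-polarised terminal alkene and the preference for a primary over a fully substituted alkyl rhodium should secure (the exo product would be a 2-aryl-2-methylbenzofuran-3-one with a quaternary carbon), and chemoselectivity for the enol ether over the trisubstituted prenyl alkene, which is too hindered to insert. Dry, acid-free conditions are required so that the enol ether is not hydrolysed.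

Step 11
Reactants: 17 (2S)-5,7-bis(methoxymethoxy)-2-[3-methoxy-5-(methoxymethoxy)phenyl]-8-(3-methylbut-2-en-1-yl)chroman-4-one
Product: 18 (2S)-5-hydroxy-7-(methoxymethoxy)-2-[3-methoxy-5-(methoxymethoxy)phenyl]-8-(3-methylbut-2-en-1-yl)chroman-4-one
Conditions: MgBr2·OEt2 (3 equiv), Et2O–CH2Cl2, 0 °C to rt; then H2O
Reagents that add atoms: none
Why: Chelation-controlled Lewis-acid cleavage of an acetal, in which magnesium bridges the C4 carbonyl oxygen and O5 so that only the peri MOM ether is activated for bromide attack, while the 7- and 3'-MOM ethers cannot chelate and the C2 stereocentre is not involved.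

Step 12
Reactants: 18 (2S)-5-hydroxy-7-(methoxymethoxy)-2-[3-methoxy-5-(methoxymethoxy)phenyl]-8-(3-methylbut-2-en-1-yl)chroman-4-one
Product: 21 (2S)-7-(methoxymethoxy)-2-[3-methoxy-5-(methoxymethoxy)phenyl]-8-(3-methylbut-2-en-1-yl)chroman-5-ol, via 5-O-methoxycarbonyl flavanone 19 (not isolated), via ortho-quinone methide 20 (not isolated)
Conditions: ClCO2Me, Et3N, THF, 0 °C; then NaBH4, H2O, 0 °C to rt
Reagents that add atoms: none
Why: Reductive deoxygenation of an ortho-acyloxy aryl ketone (carbonate formation, then NaBH4), in which hydride reduction of the C4 ketone of 19, transfer of the methoxycarbonyl group to the new alkoxide and loss of methyl carbonate give ortho-quinone methide 20, which a second hydride reduces at C4 while C2 keeps its (S) configuration.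

Step 13
Reactants: 21 (2S)-7-(methoxymethoxy)-2-[3-methoxy-5-(methoxymethoxy)phenyl]-8-(3-methylbut-2-en-1-yl)chroman-5-ol
Product: 22 (2S)-2-(3-hydroxy-5-methoxyphenyl)-8-(3-methylbut-2-en-1-yl)chroman-5,7-diol
Conditions: 3 M aq. HCl, MeOH, 40 °C
Reagents that add atoms: none
Why: Acid-catalysed transacetalisation (MOM cleavage) in methanol, in which both acetals are exchanged to dimethoxymethane, the meta-dioxygenated ring B cannot stabilise a C2 cation (no ring opening, no racemisation), and the mild acidity and temperature are chosen to avoid cyclisation of the prenyl group onto the 7-OH.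

Compound list
1 | 2,4,6-trihydroxybenzaldehyde | O=Cc1c(O)cc(O)cc1O | starting material
2 | 2-hydroxy-4,6-bis(methoxymethoxy)benzaldehyde | O=Cc1c(O)cc(OCOC)cc1OCOC | intermediate
3 | 3-chloro-3-methylbut-1-yne | C#CC(C)(C)Cl | starting material
4 | 2-[(2-methylbut-3-yn-2-yl)oxy]-4,6-bis(methoxymethoxy)benzaldehyde | O=Cc1c(OC(C)(C)C#C)cc(OCOC)cc1OCOC | intermediate
5 | 2-[(2-methylbut-3-en-2-yl)oxy]-4,6-bis(methoxymethoxy)benzaldehyde | O=Cc1c(OC(C)(C)C=C)cc(OCOC)cc1OCOC | intermediate
6 | 2,4-bis(methoxymethoxy)-5-(3-methylbut-2-en-1-yl)-6-oxocyclohexa-1,3-diene-1-carbaldehyde (ortho-dienone, racemic at C5) | O=CC1=C(OCOC)C=C(OCOC)C(CC=C(C)C)C1=O | intermediate (not isolated)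
7 | 2-hydroxy-4,6-bis(methoxymethoxy)-3-(3-methylbut-2-en-1-yl)benzaldehyde | O=Cc1c(O)c(CC=C(C)C)c(OCOC)cc1OCOC | intermediate
8 | 3-bromo-5-methoxyphenol | COc1cc(O)cc(Br)c1 | starting material
9 | 1-bromo-3-methoxy-5-(methoxymethoxy)benzene | COCOc1cc(OC)cc(Br)c1 | intermediate
10 | N-methoxy-N-methylacetamide | CC(=O)N(C)OC | starting material
11 | [3-methoxy-5-(methoxymethoxy)phenyl]lithium | [Li]c1cc(OC)cc(OCOC)c1 | intermediate (not isolated)
12 | 1-[3-methoxy-5-(methoxymethoxy)phenyl]ethan-1-one | CC(=O)c1cc(OC)cc(OCOC)c1 | intermediate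
13 | potassium 1-[3-methoxy-5-(methoxymethoxy)phenyl]ethen-1-olate | [K+].[O-]C(=C)c1cc(OC)cc(OCOC)c1 | intermediate (not isolated)
14 | 1-[3-methoxy-5-(methoxymethoxy)phenyl]ethenyl trifluoromethanesulfonate | C=C(OS(=O)(=O)C(F)(F)F)c1cc(OC)cc(OCOC)c1 | intermediate
15 | 2-{1-[3-methoxy-5-(methoxymethoxy)phenyl]ethenyl}-4,4,5,5-tetramethyl-1,3,2-dioxaborolane | C=C(B1OC(C)(C)C(C)(C)O1)c1cc(OC)cc(OCOC)c1 | intermediate
16 | 4,6-bis(methoxymethoxy)-2-({1-[3-methoxy-5-(methoxymethoxy)phenyl]ethenyl}oxy)-3-(3-methylbut-2-en-1-yl)benzaldehyde | C=C(Oc1c(CC=C(C)C)c(OCOC)cc(OCOC)c1C=O)c1cc(OC)cc(OCOC)c1 | intermediate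
17 | (2S)-5,7-bis(methoxymethoxy)-2-[3-methoxy-5-(methoxymethoxy)phenyl]-8-(3-methylbut-2-en-1-yl)chroman-4-one | COCOc1cc(OC)cc([C@@H]2CC(=O)c3c(OCOC)cc(OCOC)c(CC=C(C)C)c3O2)c1 | intermediate
18 | (2S)-5-hydroxy-7-(methoxymethoxy)-2-[3-methoxy-5-(methoxymethoxy)phenyl]-8-(3-methylbut-2-en-1-yl)chroman-4-one | COCOc1cc(OC)cc([C@@H]2CC(=O)c3c(O)cc(OCOC)c(CC=C(C)C)c3O2)c1 | intermediate
19 | methyl (2S)-7-(methoxymethoxy)-2-[3-methoxy-5-(methoxymethoxy)phenyl]-8-(3-methylbut-2-en-1-yl)-4-oxochroman-5-yl carbonate | COCOc1cc(OC)cc([C@@H]2CC(=O)c3c(OC(=O)OC)cc(OCOC)c(CC=C(C)C)c3O2)c1 | intermediate (not isolated)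
20 | (2S)-7-(methoxymethoxy)-2-[3-methoxy-5-(methoxymethoxy)phenyl]-8-(3-methylbut-2-en-1-yl)-2,3-dihydro-5H-chromen-5-one (ortho-quinone methide, C4=C4a) | COCOc1cc(OC)cc([C@@H]2CC=C3C(=O)C=C(OCOC)C(CC=C(C)C)=C3O2)c1 | intermediate (not isolated)
21 | (2S)-7-(methoxymethoxy)-2-[3-methoxy-5-(methoxymethoxy)phenyl]-8-(3-methylbut-2-en-1-yl)chroman-5-ol | COCOc1cc(OC)cc([C@@H]2CCc3c(O)cc(OCOC)c(CC=C(C)C)c3O2)c1 | intermediate
22 | (2S)-2-(3-hydroxy-5-methoxyphenyl)-8-(3-methylbut-2-en-1-yl)chroman-5,7-diol | COc1cc(O)cc([C@@H]2CCc3c(O)cc(O)c(CC=C(C)C)c3O2)c1 | target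

Total step count: 13.
Longest linear sequence: 9 steps (steps 1–4 and 9–13 from 1; the ring B branch, steps 5–8 and 9–13 from 8, is equally long).

Steps most likely to fail

1. Step 10. Decarbonylation of the acyl rhodium hydride may outrun alkene insertion and deactivate the catalyst as a rhodium carbonyl, or the hydride transfer to C2 may discriminate the alkene faces poorly. The fallback uses known chemistry, sets out from 7 and 9, and rejoins the route at 17. Addition of HC≡CMgBr (THF, 0 °C) to aldehyde 7 should give 1-[2-hydroxy-4,6-bis(methoxymethoxy)-3-(3-methylbut-2-en-1-yl)phenyl]prop-2-yn-1-ol F1. MnO2 in CH2Cl2 should oxidise it to 1-[2-hydroxy-4,6-bis(methoxymethoxy)-3-(3-methylbut-2-en-1-yl)phenyl]prop-2-yn-1-one F2. Et2NH in EtOH (amine conjugate addition, 6-endo ring closure, loss of the amine) should then close it to 5,7-bis(methoxymethoxy)-8-(3-methylbut-2-en-1-yl)-4H-chromen-4-one F3. In parallel, bromide 9 is converted into aryllithium 11 as in step 6, trapped with B(OiPr)3 and hydrolysed to [3-methoxy-5-(methoxymethoxy)phenyl]boronic acid F4. Rhodium-catalysed asymmetric 1,4-addition of F4 to F3 ([Rh(OH)(cod)]2, an electron-poor atropisomeric bisphosphine of the MeO-BIPHEP family, toluene–H2O, no added base, rt) is an established enantioselective entry to 2-arylchroman-4-ones from chromones and should deliver 17.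

2. Step 9. C–O bond formation at the doubly ortho-substituted, hydrogen-bonded phenol may be slow, so that protodeboronation and homocoupling consume the alkenyl boronate. The fallback sets out from 7 and triflate 14 (step 8 is skipped) and rejoins at 16. It is a zerovalent-palladium-catalysed C–O cross-coupling of the phenol with the alkenyl triflate (Pd2(dba)3, a bulky di-tert-butyl biarylphosphine, K3PO4, toluene, 80 °C), a known way to aryl enol ethers in which the vinyl partner is the electrophile. It makes no new compound (F0).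

3. Step 11. Site selectivity may be lost, with the 7- or 3'-MOM ether cleaved alongside the peri one. The fallback sets out from 17 and rejoins at 22. Global MOM cleavage (3 M aq. HCl, MeOH, 40 °C) should give (2S)-5,7-dihydroxy-2-(3-hydroxy-5-methoxyphenyl)-8-(3-methylbut-2-en-1-yl)chroman-4-one F5. Excess ClCO2Me and Et3N (THF, 0 °C) should convert all three phenols into the tris(methyl carbonate) (2S)-2-{3-methoxy-5-[(methoxycarbonyl)oxy]phenyl}-8-(3-methylbut-2-en-1-yl)-4-oxochroman-5,7-diyl bis(methyl carbonate) F6. NaBH4 in THF–H2O should remove the C4 oxygen by the same carbonate-transfer and quinone-methide pathway as in step 12, giving (2S)-5-hydroxy-2-{3-methoxy-5-[(methoxycarbonyl)oxy]phenyl}-8-(3-methylbut-2-en-1-yl)chroman-7-yl methyl carbonate F7. Degassed aqueous NaOH in MeOH at 0 °C should cleave the two remaining aryl carbonates to 22.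

Further compounds
F1 | step 10 | 1-[2-hydroxy-4,6-bis(methoxymethoxy)-3-(3-methylbut-2-en-1-yl)phenyl]prop-2-yn-1-ol (racemic) | C#CC(O)c1c(O)c(CC=C(C)C)c(OCOC)cc1OCOC
F2 | step 10 | 1-[2-hydroxy-4,6-bis(methoxymethoxy)-3-(3-methylbut-2-en-1-yl)phenyl]prop-2-yn-1-one | C#CC(=O)c1c(O)c(CC=C(C)C)c(OCOC)cc1OCOC
F3 | step 10 | 5,7-bis(methoxymethoxy)-8-(3-methylbut-2-en-1-yl)-4H-chromen-4-one | O=c1ccoc2c(CC=C(C)C)c(OCOC)cc(OCOC)c12
F4 | step 10 | [3-methoxy-5-(methoxymethoxy)phenyl]boronic acid | COCOc1cc(OC)cc(B(O)O)c1
F0 | step 9 | none | none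
F5 | step 11 | (2S)-5,7-dihydroxy-2-(3-hydroxy-5-methoxyphenyl)-8-(3-methylbut-2-en-1-yl)chroman-4-one | COc1cc(O)cc([C@@H]2CC(=O)c3c(O)cc(O)c(CC=C(C)C)c3O2)c1
F6 | step 11 | (2S)-2-{3-methoxy-5-[(methoxycarbonyl)oxy]phenyl}-8-(3-methylbut-2-en-1-yl)-4-oxochroman-5,7-diyl bis(methyl carbonate) | COC(=O)Oc1cc(OC)cc([C@@H]2CC(=O)c3c(OC(=O)OC)cc(OC(=O)OC)c(CC=C(C)C)c3O2)c1
F7 | step 11 | (2S)-5-hydroxy-2-{3-methoxy-5-[(methoxycarbonyl)oxy]phenyl}-8-(3-methylbut-2-en-1-yl)chroman-7-yl methyl carbonate | COC(=O)Oc1cc(OC)cc([C@@H]2CCc3c(O)cc(OC(=O)OC)c(CC=C(C)C)c3O2)c1
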